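The readings are simulated for substances that don't exist.

The ring is what I want, but the flask also turns it into over-reaction product, so what I can take is a peak, and I need its height and its time.

| flask | starting material | protic impurity | remark | time |
|---|---|---|---|---|
| birch | 2 M | 0.20 M | the very flask that is asked about, followed so far |  |
| flask | 2.0 M | 0.200 M |  | 2.5 d |

birch run (percent of the starting material charged)

| time / h | ring / % | starting material / % |
|---|---|---|
| 1.33 | 30 | 28 |
| 2.50 | 43 | 17 |
| 5.00 | 48 | 7 |
| 8.00 | 43 | 2 |
| 15.0 | 29 | 3 |
| 30.0 | 10 | 0 |

(readings scatter by 2 percentage points)

1. the best time, 2.5 d at the latest, for ring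
2. the amount of ring, in percent of the starting material charged, at that time
3. earliest time at which at least nineteen twentieths of that best amount are there, in d
4. latest time at which they still are, in d

The birch run is this same flask. Its starting material falls from 28% at 1.33 h to 7% at 5.00 h, which reads as a rate of 0.378 h⁻¹. Its ring falls from 43% at 8.00 h to 10% at 30.0 h, a slower rate of 0.0663 h⁻¹.

I follow one molecule through two extreme flasks. In the first, each molecule of starting material becomes ring at the first of these rates and the ring then decays at the second. The peak comes at 5.59 h and holds 69.0% of the charge. I call this the keep, the fraction of the charge that a chain without forks holds as ring at its peak. In the second, the ring never decays, but each molecule meets forks towards the open dimer and the quenched substrate. The ring climbs to the chance of choosing ring, the selectivity, and stays there.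

The real flask has both, so I take its peak as chance times keep. The reading of 48% at 5.00 h then gives a chance of 69.5%.

The forecast gives 48% at 0.2 d, with a window from 0.125 d to 0.3 d. Its ground: “The times are read straight from the birch run, since it is the same flask.” My peak time of 0.233 d is later than its time.

The flask gives 47.6% at 0.212 d, with a window from 0.142 d to 0.308 d.

    starting material → ring (k = 0.00830 min⁻¹)
    2 starting material → open dimer (k = 0.00180 M⁻¹ min⁻¹)
    starting material + protic impurity → quenched substrate (k = 0.0220 M⁻¹ min⁻¹)
    starting material ⇌ dormant form (K = 0.420, k = 0.0280 min⁻¹)
    ring → over-reaction product (k = 0.00120 min⁻¹)

Dividing 47.6% by the keep gives a chance of 69.0% for this flask, and its ring plus over-reaction product stand at 70.6% after 2.50 d. The neighbour flask charged with 0.80 M of protic impurity holds 37.2% as quenched substrate after 2.50 d, and its ring plus over-reaction product stand at 49.9%. Taking that sum as the neighbour's chance and carrying over the keep read from the birch run as an estimate, I get 34.4%, and the neighbour's best ring is 34.9%.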